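**Retrosynthetic overview**
1. Aryl half, traced back to bought phloroglucinol 1 and isobutyryl chloride 2: the C-acyl bond (ketone 3), then the C–Br bond (4) and three O-acetyl bonds (bromo triacetate 5).
2. Alkyl half, traced back to bought (S)-linalool 6, which supplies the only stereocentre: anti-Markovnikov functionalisation of the vinyl group (borane 7, diol 8, primary bromide 9).
3. Key disconnection: the aryl–CH2 bond of triacetate 10, made from 5 + 9 in a blue-light NiCl2·glyme / Ir[dF(CF3)ppy]2(dtbbpy)PF6 cross-electrophile coupling.
4. Final disconnection: the three acetate esters of 10, giving target 11.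
5. Rings: none is formed; the benzene ring is bought in 1 and carried through.

Assumption: (S)-(+)-linalool 6 (coriandrol) is bought enantioenriched; the ee of 11 is that of the lot used, because no step touches the carbinol centre.

**Step 1**
Reactants: 1 phloroglucinol; 2 isobutyryl chloride
Product: 3 2-methyl-1-(2,4,6-trihydroxyphenyl)propan-1-one (phlorisobutyrophenone)
Conditions: AlCl3 (4 equiv), PhNO2, rt → 65 °C; then ice, 2 M HCl
Reagents that add atoms: none
Why: Friedel–Crafts C-acylation of the strongly activated triol, where the chelated ketone deactivates the ring so that mono-acylation dominates; no stereocentre is involved.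

**Step 2**
Reactants: 3 phlorisobutyrophenone
Product: 5 2-bromo-4-(2-methylpropanoyl)benzene-1,3,5-triyl triacetate, via bromotriol 4 (not isolated)
Conditions: NBS (1.0 equiv, slow addition), MeCN, −30 → 0 °C; then Ac2O, pyridine, DMAP (cat.), 0 °C → rt
Reagents that add atoms: N-bromosuccinimide, O=C1CCC(=O)N1Br; acetic anhydride, CC(=O)OC(C)=O
Why: electrophilic aromatic bromination at one of the two equivalent free ring positions, then O-acetylation of all three phenols, which turns the easily oxidised, weak-C–Br bromophenol into an ordinary, electron-poorer aryl bromide; no stereocentre is involved.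

**Step 3**
Reactants: 6 (S)-linalool
Product: 8 (3S)-3,7-dimethyloct-6-ene-1,3-diol, via alkylborane 7 (not isolated)
Conditions: 9-BBN (1.3 equiv), THF, 0 °C → rt; then 3 M NaOH, 30% H2O2, 0 °C → rt
Reagents that add atoms: 9-borabicyclo[3.3.1]nonane (9-BBN; its atoms stay only in 7), B1C2CCCC1CCC2; hydrogen peroxide, OO
Why: Brown hydroboration–oxidation, in which 9-BBN adds anti-Markovnikov to the monosubstituted vinyl group far faster than to the trisubstituted alkene; the quaternary carbinol centre of 6 is a spectator and is retained (7 is formally R only because boron ranks below carbon).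

**Step 4**
Reactants: 8 (3S)-3,7-dimethyloct-6-ene-1,3-diol
Product: 9 (3S)-1-bromo-3,7-dimethyloct-6-en-3-ol
Conditions: CBr4, PPh3, CH2Cl2, 0 °C
Reagents that add atoms: carbon tetrabromide, BrC(Br)(Br)Br
Why: Appel reaction, in which only the primary alcohol forms the alkoxyphosphonium ion and is displaced by bromide (SN2) while the hindered tertiary alcohol stays; the stereocentre is untouched.

**Step 5**
Reactants: 5 2-bromo-4-(2-methylpropanoyl)benzene-1,3,5-triyl triacetate; 9 (3S)-1-bromo-3,7-dimethyloct-6-en-3-ol (1.8 equiv)
Product: 10 2-[(3S)-3-hydroxy-3,7-dimethyloct-6-en-1-yl]-4-(2-methylpropanoyl)benzene-1,3,5-triyl triacetate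
Conditions: Ir[dF(CF3)ppy]2(dtbbpy)PF6 (1 mol%), NiCl2·glyme (10 mol%), dtbbpy (12 mol%), (Me3Si)3SiH (1.2 equiv), Na2CO3 (2 equiv), DME, 450 nm LEDs, 25 °C
Reagents that add atoms: none
Why: Proposed new method: silyl-radical-mediated nickel/photoredox cross-electrophile coupling applied to a fully substituted 2,6-bis(acyloxy)aryl bromide (a masked C-halophloroglucinol), where blue-light-excited Ir[dF(CF3)ppy]2(dtbbpy)PF6 oxidises bromide to a bromine atom that takes H from (Me3Si)3SiH, the silyl radical abstracts bromine from 9 to give the primary C1 radical (a 3-hydroxycitronellyl-type radical whose 6-exo closure and 1,5-H shift are slow, and which never places a radical at C2 where 5-exo cyclisation onto the prenyl alkene would be fast), zerovalent nickel inserts into the C–Br bond of 5 (made electron-poorer by three acetoxy groups and the ketone), the divalent aryl nickel bromide captures the radical and the trivalent nickel species reductively eliminates the aryl–CH2 bond, with the flanking acetoxy groups expected to be small enough at the ortho atoms (and possibly hemilabile O-donors) for capture to compete; the closest known reaction type is the silyl-radical nickel/photoredox coupling of unhindered or mono-ortho-substituted aryl bromides with alkyl bromides; the stereocentre is a spectator.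

**Step 6**
Reactants: 10 coupled triacetate
Product: 11 1-{2,4,6-trihydroxy-3-[(3S)-3-hydroxy-3,7-dimethyloct-6-en-1-yl]phenyl}-2-methylpropan-1-one (target)
Conditions: K2CO3 (0.5 equiv), degassed MeOH, Ar, 0 °C → rt; then pH 5 phosphate buffer
Reagents that add atoms: none
Why: base-mediated transesterification (methanolysis) of the three activated aryl acetates under non-acidic conditions, so the tertiary alcohol cannot ionise or close onto the ortho phenol to a chroman and the stereocentre is kept.

**Compound list**
1 | phloroglucinol (benzene-1,3,5-triol) | Oc1cc(O)cc(O)c1 | starting material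
2 | isobutyryl chloride (2-methylpropanoyl chloride) | CC(C)C(Cl)=O | starting material
3 | 2-methyl-1-(2,4,6-trihydroxyphenyl)propan-1-one (phlorisobutyrophenone) | CC(C)C(=O)c1c(O)cc(O)cc1O | intermediate
4 | 1-(3-bromo-2,4,6-trihydroxyphenyl)-2-methylpropan-1-one | CC(C)C(=O)c1c(O)cc(O)c(Br)c1O | intermediate (not isolated)
5 | 2-bromo-4-(2-methylpropanoyl)benzene-1,3,5-triyl triacetate | CC(C)C(=O)c1c(OC(C)=O)cc(OC(C)=O)c(Br)c1OC(C)=O | intermediate
6 | (S)-(+)-linalool, (3S)-3,7-dimethylocta-1,6-dien-3-ol | CC(C)=CCC[C@](C)(O)C=C | starting material
7 | (3R)-1-(9-borabicyclo[3.3.1]nonan-9-yl)-3,7-dimethyloct-6-en-3-ol (same spatial arrangement as 6; descriptor changes because boron ranks below carbon) | CC(C)=CCC[C@](C)(O)CCB1C2CCCC1CCC2 | intermediate (not isolated)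
8 | (3S)-3,7-dimethyloct-6-ene-1,3-diol | CC(C)=CCC[C@](C)(O)CCO | intermediate
9 | (3S)-1-bromo-3,7-dimethyloct-6-en-3-ol | CC(C)=CCC[C@](C)(O)CCBr | intermediate
10 | 2-[(3S)-3-hydroxy-3,7-dimethyloct-6-en-1-yl]-4-(2-methylpropanoyl)benzene-1,3,5-triyl triacetate | CC(C)=CCC[C@](C)(O)CCc1c(OC(C)=O)cc(OC(C)=O)c(C(=O)C(C)C)c1OC(C)=O | intermediate
11 | 1-{2,4,6-trihydroxy-3-[(3S)-3-hydroxy-3,7-dimethyloct-6-en-1-yl]phenyl}-2-methylpropan-1-one | CC(C)=CCC[C@](C)(O)CCc1c(O)cc(O)c(C(=O)C(C)C)c1O | target

**Step count**
Total step count: 6 (steps 2 and 3 are one-flask, two-stage operations).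
Longest linear sequence: 4 steps (6 → 8 → 9 → 10 → 11; the aryl branch 1 → 3 → 5 → 10 → 11 is equally long).

**Three steps most likely to fail**

Step 5 (the proposed new coupling). The aryl bromide carries two ortho acetoxy groups, and di-ortho-substituted aryl halides are generally poor partners in nickel-bipyridine radical couplings. If radical capture at the shielded nickel centre is too slow, 5 and 9 are simply reduced. The fallback is a two-electron palladium B-alkyl Suzuki–Miyaura coupling, known chemistry that does not need radical capture at a hindered metal. It sets out from 5 and from alkylborane 7, made in the flask from 6 and 9-BBN as in the first stage of step 3 and used without oxidation. With Pd(OAc)2, SPhos and CsF in THF at 50 °C it gives triacetate 10, where it comes back to the route. New compounds on the way: none F0.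

Step 2 (mono-bromination). Ketone 3 has two equivalent, very reactive ring positions, so dibromide and unreacted 3 may accompany 4. The fallback buys the bromine already in place. It sets out from 2, which acylates 2-bromo-1,3,5-trimethoxybenzene F1 (AlCl3, CH2Cl2, 0 °C) to 1-(3-bromo-2,4,6-trimethoxyphenyl)-2-methylpropan-1-one F2. BBr3 in CH2Cl2 (−78 °C → rt) then cleaves the three methyl ethers to bromotriol 4, where it comes back to the route; 4 is acetylated to 5 as in the second stage of step 2.

Step 4 (Appel bromination of the 1,3-diol). The alkoxyphosphonium ion could be closed by the tertiary hydroxyl to an oxetane, or adventitious HBr could dehydrate the tertiary alcohol. The fallback replaces phosphonium activation by a sulfonate displacement. It sets out from diol 8, which is tosylated selectively at the primary hydroxyl (TsCl, Et3N, DMAP cat., CH2Cl2, 0 °C) to (3S)-3-hydroxy-3,7-dimethyloct-6-en-1-yl 4-methylbenzenesulfonate F3. LiBr in acetone at 40 °C then gives bromide 9, where it comes back to the route.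

**Further compounds**
F1 | step 2 | 2-bromo-1,3,5-trimethoxybenzene | COc1cc(OC)c(Br)c(OC)c1
F2 | step 2 | 1-(3-bromo-2,4,6-trimethoxyphenyl)-2-methylpropan-1-one | COc1cc(OC)c(C(=O)C(C)C)c(OC)c1Br
F3 | step 4 | (3S)-3-hydroxy-3,7-dimethyloct-6-en-1-yl 4-methylbenzenesulfonate | CC(C)=CCC[C@](C)(O)CCOS(=O)(=O)c1ccc(C)cc1
F0 | step 5 | none | none
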